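**Plan**
- Retrosynthetic cuts, in order: the C3–C4 bond of ring C (the ketone becomes an aryl aldehyde and C2–C3 becomes the double bond of a 1-aryl vinyl ether); the formyl C–C bond on ring A; the vinyl CH2 (back to an aryl 4-methoxybenzoate); the ester C–O bond; the phenol C–O bond.
- Enabling feature: C4 sits directly on ring A at C4a, and C2 carries one hydrogen two atoms away, so C4(=O)–C3H2–C2(H) is an aldehyde C–H bond added across a C2=C3 double bond. O1 on C8a, ortho to C4a, is the tether, and the only C–H left on the pentaoxygenated ring A is the one at C4a.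
- Forward order: ring A is oxygenated to 2,3,4,5-tetramethoxyphenol; ring B is joined as an ester and the ester C=O is methylenated; ring A is formylated at its last C–H; ring C is closed last.
- Stereochemistry: the ring-closure precursor is achiral. C2 (S) is created in the ring closure by the chiral bisphosphine on rhodium and is not exposed to acid or base afterwards.

Key step: step 5

Assumption: DTBM-SEGPHOS is used as the antipode that delivers hydride to the Re face of the alkene carbon that becomes C2, which gives 2S; the sense of induction on an enol ether of this kind has no direct analogue.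

Step 1
Reactants: 1 1,2,3,4-tetramethoxybenzene
Product: 4 2,3,4,5-tetramethoxyphenol, via (2,3,4,5-tetramethoxyphenyl)lithium 2 (not isolated), via dimethyl (2,3,4,5-tetramethoxyphenyl)boronate 3 (not isolated)
Conditions: n-BuLi, TMEDA, THF, 0 °C; B(OMe)3, −78 °C to rt; AcOH, 30 % aq. H2O2, 0 °C to rt
Reagents that add atoms: hydrogen peroxide (OO)
Why: Directed ortho-metalation next to a methoxy group at one of the two equivalent free positions, borylation, and boronate oxidation (1,2-shift of the aryl group from boron to oxygen) should give the phenol, a standard arene-to-phenol sequence for polymethoxybenzenes.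

Step 2
Reactants: 4 2,3,4,5-tetramethoxyphenol; 5 4-methoxybenzoyl chloride
Product: 6 2,3,4,5-tetramethoxyphenyl 4-methoxybenzoate
Conditions: Et3N, DMAP (cat.), CH2Cl2, 0 °C to rt
Reagents that add atoms: none
Why: DMAP-catalysed acylation of a phenol by an acid chloride (nucleophilic acyl substitution) should proceed cleanly and joins ring B and the future C2 to O1.

Step 3
Reactants: 6 2,3,4,5-tetramethoxyphenyl 4-methoxybenzoate
Product: 7 1-{[1-(4-methoxyphenyl)ethenyl]oxy}-2,3,4,5-tetramethoxybenzene
Conditions: Cp2TiMe2 (2.5 equiv), toluene–THF, 65 °C, dark; filtration through basic alumina (1 % Et3N in the eluent)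
Reagents that add atoms: dimethyltitanocene, Cp2TiMe2 (C[Ti](C)(C1C=CC=C1)C1C=CC=C1)
Why: Petasis methylenation, in which the titanocene methylidene formed on heating adds [2+2] to the ester carbonyl and cycloreverts to the enol ether, is established for aryl benzoates and is non-acidic, so the acid-labile 1-aryl vinyl ether should survive.

Step 4
Reactants: 7 1-{[1-(4-methoxyphenyl)ethenyl]oxy}-2,3,4,5-tetramethoxybenzene
Product: 10 2-{[1-(4-methoxyphenyl)ethenyl]oxy}-3,4,5,6-tetramethoxybenzaldehyde, via ring A aryllithium 8 (not isolated), via lithium hemiaminal alkoxide 9 (not isolated)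
Conditions: n-BuLi (1.15 equiv), THF, −78 to −30 °C; DMF, −78 to 0 °C; H2O
Reagents that add atoms: N,N-dimethylformamide (CN(C)C=O)
Why: Directed ortho-metalation should be selective because the only hydrogen on ring A lies between the vinyloxy oxygen and a methoxy oxygen, and formylation of the aryllithium with DMF (Bouveault-type) followed by a basic aqueous quench spares the enol ether.

Step 5
Reactants: 10 2-{[1-(4-methoxyphenyl)ethenyl]oxy}-3,4,5,6-tetramethoxybenzaldehyde
Product: 11 (2S)-5,6,7,8,4'-pentamethoxyflavanone
Conditions: [Rh(cod)Cl]2 (2.5 mol %), DTBM-SEGPHOS (5.5 mol %, the antipode that leads to the 2S ketone), NaB[3,5-(CF3)2C6H3]4 (5 mol %), THF, 4 Å MS, 60 °C, argon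
Reagents that add atoms: none
Why: Proposed new method: oxidative addition of the formyl C–H bond to the cationic monovalent rhodium bisphosphine fragment gives an acyl rhodium hydride (trivalent rhodium), the tethered enol ether coordinates, the hydride migrates to the aryl- and oxygen-bearing alkene carbon (future C2) to leave a seven-membered acyl alkyl rhodacycle with rhodium on the terminal CH2, and C–C reductive elimination forms the C3–C4 bond and releases the catalyst. The closest known reaction type is the rhodium bisphosphine catalysed enantioselective intramolecular hydroacylation of 1,1-disubstituted alkenes held ortho to a benzaldehyde, in which the hydride goes to the substituted alkene carbon and the acyl group to the CH2 (2-(1-substituted vinyl)benzaldehydes to 3-substituted indanones, 2-(2-substituted allyl)benzaldehydes to 3-substituted 1-tetralones); the substrate here is the oxygen-tethered enol ether analogue, a class on which this has not been shown. Ring C closes in a formal 6-endo-trig mode, the acyl carbon bonding to the terminal alkene carbon so that both alkene carbons become ring atoms. The single new stereocentre C2 is set in the hydride insertion, where the chiral pocket of the ligand should select the Re face of the alkene carbon, which corresponds to 2S. The step needs acyl transfer to CH2 (not to the substituted carbon, which would give a 2-aryl-2-methylbenzofuran-3-one) and insertion faster than decarbonylation: the 1,1-disubstitution disfavours a tertiary alkyl rhodium, the alkene has no allylic hydrogen and so cannot isomerise, and the methoxy oxygen ortho to the acyl group (future C5–OMe) can occupy a site on the acyl hydride and slow CO loss. The neutral aprotic medium matters because the enol ether of 10 hydrolyses with acid and the flavanone racemises with base through ring opening to the chalcone.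

**Compound list**
1 | 1,2,3,4-tetramethoxybenzene | COc1ccc(OC)c(OC)c1OC | starting material
2 | (2,3,4,5-tetramethoxyphenyl)lithium (not isolated) | [Li]c1cc(OC)c(OC)c(OC)c1OC | intermediate
3 | dimethyl (2,3,4,5-tetramethoxyphenyl)boronate (not isolated) | COB(OC)c1cc(OC)c(OC)c(OC)c1OC | intermediate
4 | 2,3,4,5-tetramethoxyphenol | COc1cc(O)c(OC)c(OC)c1OC | intermediate
5 | 4-methoxybenzoyl chloride | COc1ccc(C(=O)Cl)cc1 | starting material
6 | 2,3,4,5-tetramethoxyphenyl 4-methoxybenzoate | COc1ccc(C(=O)Oc2cc(OC)c(OC)c(OC)c2OC)cc1 | intermediate
7 | 1-{[1-(4-methoxyphenyl)ethenyl]oxy}-2,3,4,5-tetramethoxybenzene | COc1ccc(C(=C)Oc2cc(OC)c(OC)c(OC)c2OC)cc1 | intermediate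
8 | {2-[1-(4-methoxyphenyl)ethenyloxy]-3,4,5,6-tetramethoxyphenyl}lithium (not isolated) | [Li]c1c(OC)c(OC)c(OC)c(OC)c1OC(=C)c1ccc(OC)cc1 | intermediate
9 | lithium (dimethylamino){2-[1-(4-methoxyphenyl)ethenyloxy]-3,4,5,6-tetramethoxyphenyl}methanolate (not isolated) | [Li]OC(N(C)C)c1c(OC)c(OC)c(OC)c(OC)c1OC(=C)c1ccc(OC)cc1 | intermediate
10 | 2-{[1-(4-methoxyphenyl)ethenyl]oxy}-3,4,5,6-tetramethoxybenzaldehyde | O=Cc1c(OC)c(OC)c(OC)c(OC)c1OC(=C)c1ccc(OC)cc1 | intermediate
11 | (2S)-5,6,7,8,4'-pentamethoxyflavanone | COc1ccc([C@@H]2CC(=O)c3c(OC)c(OC)c(OC)c(OC)c3O2)cc1 | target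

**Totals**
Total step count: 5. Longest linear sequence: 5 steps (1 to 11).

**Steps most likely to fail**

Step 5. Decarbonylation of the acyl rhodium hydride may outrun alkene insertion, insertion may go with the other regiochemistry, facial selectivity in the hydride transfer may be poor, or the enol ether may hydrolyse with adventitious acid. The fallback, built from established reactions, sets out from 4 and comes back at 11. Phenol 4 is C-acetylated at its one free ortho position (BF3·OEt2, AcOH, 90 °C) to 1-(2-hydroxy-3,4,5,6-tetramethoxyphenyl)ethan-1-one F1. Condensation with DMF dimethyl acetal (toluene, 100 °C) gives (E)-3-(dimethylamino)-1-(2-hydroxy-3,4,5,6-tetramethoxyphenyl)prop-2-en-1-one F2. Acid (conc. HCl, CH2Cl2, rt) closes this to 5,6,7,8-tetramethoxy-4H-chromen-4-one F3. Enantioselective conjugate addition of 4-methoxyphenylboronic acid to F3 (Pd(OCOCF3)2 as divalent palladium source, t-BuPyOx, NH4PF6, H2O, ClCH2CH2Cl, 60 °C; the (R) ligand is taken first and its antipode if the sense is opposite) should give 11 under neutral conditions.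

Step 4. The alkyllithium may add across the styrene-type double bond, or metalation on ring B may compete with deprotonation on ring A. The fallback sets out from 6 and comes back at 10; it replaces site-selective deprotonation by bromine–lithium exchange at a ring carbon that already carries the halogen. Ester 6 is brominated at the only free, doubly activated position of ring A (NBS, MeCN, 0 °C) to 2-bromo-3,4,5,6-tetramethoxyphenyl 4-methoxybenzoate F4. Petasis methylenation as in step 3 gives 1-bromo-2-{[1-(4-methoxyphenyl)ethenyl]oxy}-3,4,5,6-tetramethoxybenzene F5. Bromine–lithium exchange (t-BuLi, 2.1 equiv, THF, −78 °C) is much faster than addition to the alkene and gives 8, which is formylated with DMF through 9 to 10.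

Step 3. Methylenation of the donor-deactivated, ortho-substituted aryl ester may be incomplete, and the enol ether may hydrolyse on isolation. The fallback sets out from 4 and comes back at 7, forming the double bond by elimination instead of carbonyl methylenation. Commercial 2-bromo-1-(4-methoxyphenyl)ethan-1-one is reduced (NaBH4, MeOH, 0 °C) to racemic 2-bromo-1-(4-methoxyphenyl)ethan-1-ol F6. Mitsunobu etherification of 4 with F6 (PPh3, DIAD, THF, 0 °C to rt) gives racemic 1-[2-bromo-1-(4-methoxyphenyl)ethoxy]-2,3,4,5-tetramethoxybenzene F7. Dehydrobromination (KOtBu, THF, 0 °C), in which the only available β-hydrogen is the benzylic one, should give 7.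

**Further compounds**
F1 | step 5 | 1-(2-hydroxy-3,4,5,6-tetramethoxyphenyl)ethan-1-one | CC(=O)c1c(O)c(OC)c(OC)c(OC)c1OC
F2 | step 5 | (E)-3-(dimethylamino)-1-(2-hydroxy-3,4,5,6-tetramethoxyphenyl)prop-2-en-1-one | CN(C)/C=C/C(=O)c1c(O)c(OC)c(OC)c(OC)c1OC
F3 | step 5 | 5,6,7,8-tetramethoxy-4H-chromen-4-one | COc1c(OC)c(OC)c2occc(=O)c2c1OC
F4 | step 4 | 2-bromo-3,4,5,6-tetramethoxyphenyl 4-methoxybenzoate | COc1ccc(C(=O)Oc2c(Br)c(OC)c(OC)c(OC)c2OC)cc1
F5 | step 4 | 1-bromo-2-{[1-(4-methoxyphenyl)ethenyl]oxy}-3,4,5,6-tetramethoxybenzene | COc1ccc(C(=C)Oc2c(Br)c(OC)c(OC)c(OC)c2OC)cc1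
F6 | step 3 | 2-bromo-1-(4-methoxyphenyl)ethan-1-ol (racemic) | COc1ccc(C(O)CBr)cc1
F7 | step 3 | 1-[2-bromo-1-(4-methoxyphenyl)ethoxy]-2,3,4,5-tetramethoxybenzene (racemic) | COc1ccc(C(CBr)Oc2cc(OC)c(OC)c(OC)c2OC)cc1
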